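Late in the north-east run target barely moves: 66.7% at 5.00 d, 67.1% at 6.00 d. I have to decide what to change in the next flask, and that reading is my tool.

| flask | starting material | reagent in the second phase | protic impurity | remark | time | volume of the second phase over the first |
|---|---|---|---|---|---|---|
| north-east | 0.044 M | 0.158 M | 4.4 mM | run made earlier |  |  |
| west | 0.18 M | 0.158 M | 4.4 mM | run made earlier |  |  |
| south | 0.088 M | 0.32 M | 4.4 mM | run made earlier |  |  |
| flask | 0.088 M | 0.158 M | 4.40 mM |  | 6.0 d | 1.0 |

| run | time / d | target / % | starting material / % |
|---|---|---|---|
| north-east | 0.833 | 23.3 | 66.3 |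
| north-east | 1.67 | 40.2 | 48.4 |
| north-east | 2.50 | 52.0 | 34.6 |
| north-east | 3.00 | 56.7 | 27.3 |
| north-east | 4.00 | 63.7 | 17.8 |
| north-east | 5.00 | 66.7 | 12.6 |
| north-east | 6.00 | 67.1 | 9.1 |
| west | 0.833 | 10.1 | 87.0 |
| west | 1.67 | 18.2 | 79.4 |
| west | 2.50 | 24.9 | 71.7 |
| west | 3.00 | 28.3 | 68.2 |
| west | 4.00 | 35.7 | 61.1 |
| west | 5.00 | 40.6 | 56.3 |
| west | 6.00 | 45.1 | 50.8 |
| south | 0.500 | 20.4 | 74.6 |
| south | 0.833 | 31.6 | 62.7 |
| south | 1.67 | 52.5 | 39.6 |
| south | 3.00 | 69.3 | 16.5 |
| south | 6.00 | 65.6 | 2.1 |

(readings scatter by 0.5 percentage points)

- in the second phase: reagent in the second phase; everything else is in the first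
- charges count per volume of the first phase; a concentration in a rate is the amount of a species over the volume of its own phase; every rate counts per litre of the first phase
- the earlier runs hold the two phases in the same ratio of volumes as the flask asked about

1. amount of target at 6.0 d, in percent of the starting material charged
2. the change that raises the amount of target at 6.0 d, in percent of the starting material charged most ("none" if none brings more than 2 percentage points) (cedar / ash / none)
3. amount of target at 6.0 d, in percent of the starting material charged, after cedar

If target is lost to the same reagent that makes it, the reagent cancels, and target stops rising where starting material over target reaches a fixed ratio, the selectivity factor. I call it the turning ratio, and take a rough value from the last north-east pair, 0.136: that is one scattered pair, read where target has nearly stopped rising, so it is a guide and not the fixed ratio itself. Above it target still rises; below it target falls.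

The south run holds twice the reagent of the flask, with the same starting material and impurity, so it stands for ash. Its ratio is 0.238 at 3.00 d, above the turning ratio, and 0.0320 at 6.00 d, below it. Target has dropped from 69.3% to 65.6%, so ash overshoots.

The west run charges 4.09 times the starting material of the north-east run, yet its first reading holds 1.77 times the molar target. Transfer therefore shares the control, and doubling it should speed the flask by less than doubling the reagent. So I choose cedar, expect about 69.3% from it, and put the flask itself below that.

The forecast gives 65.3%, cedar and 69.4%, holding that “Doubling reagent essentially repeats the south run”.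

The flask gives 64.4%, and cedar gives 69.9%, a gain of 5.5 percentage points against 1.4 points for ash. At 2.24 d the flask makes target 12.6 times faster than it uses it up.

    reagent in the reaction phase → decomposition product (k = 6.33 × 10⁻⁸ s⁻¹)
    reagent in the reaction phase + target → over-reacted product (k = 7.28 × 10⁻⁴ M⁻¹ s⁻¹)
    reagent in the reaction phase ⇌ reagent in the second phase, rate k3*([reagent in the reaction phase] - [reagent in the second phase]/K3) per volume of the first phase (partition coefficient = 92.0, kL = 1.92 × 10⁻⁴ s⁻¹)
    starting material + protic impurity → quenched substrate (k = 0.00133 M⁻¹ s⁻¹)
    reagent in the reaction phase → decomposed reagent (k = 3.95 × 10⁻⁵ s⁻¹)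
    starting material + reagent in the reaction phase → target (k = 0.00610 M⁻¹ s⁻¹)

At 6.00 d the flask's ratio is 0.370, above the turning ratio, so target is still rising. The same flask read at 10.0 d stands at 0.148, still above my rough value, with 71.0% target, and at 12.0 d it holds 71.1%.

The data are simulated for substances that don't exist, noise included.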